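Answer 3 questions about flasks beta and alpha, using 3 earlier runs in which the single product was the one species read.

- which of these holds the largest part of the substrate at the end of beta (substrate / bis adduct / other mono adduct / single product)
- which of these holds the largest part of the substrate at the end of alpha (substrate / bis adduct / other mono adduct / single product)
- amount of single product at the end of beta, in percent of the substrate charged

| setting | amber | red | violet | beta | alpha |
|---|---|---|---|---|---|
| substrate | 0.050 M | 0.050 M | 0.050 M | 0.050 M | 0.050 M |
| partner | 0.021 M | 0.047 M | 0.089 M | 0.0250 M | 0.0750 M |
| remark | run made earlier | run made earlier | run made earlier |  |  |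
| time |  |  |  | 2.5 h | 2.5 h |

| run | time / h | single product / % |
|---|---|---|
| amber | 0.200 | 7.7 |
| amber | 0.417 | 2.4 |
| amber | 0.667 | 0.3 |
| amber | 1.33 | 0.5 |
| amber | 2.50 | 0 |
| red | 0.200 | 13.3 |
| red | 0.417 | 5.1 |
| red | 0.667 | 1.2 |
| red | 1.33 | 0 |
| red | 2.50 | 0 |
| violet | 0.200 | 20.6 |
| violet | 0.667 | 3.7 |
| violet | 1.33 | 0.2 |
| violet | 2.00 | 0 |
| violet | 2.50 | 0 |

(each reading ± 0.5 percentage points)



Begin with the single product. In the red run it falls from 13.3% to 5.1% between 0.200 h and 0.417 h, a read time constant of 0.226 h. The asked 2.5 h spans 11.1 such constants, and amber, red and violet read 0%, 0% and 0% at 2.50 h, so expect about zero in beta.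

For a first answer, let each partner take a fresh substrate before any second addition. Beta then keeps 50.0% of its substrate, and alpha ends with no substrate, bis adduct level with other mono adduct. But no reading shows that the first addition is the faster, so put the unknown substrate left back in.

Suppose partner, the limiting reagent, reaches 0 and the single product reads zero. Substrate, other mono adduct and bis adduct then sum to the charge, while other mono adduct plus twice bis adduct equals the partner charge over the substrate charge. Subtract the first balance from the second: bis adduct minus substrate equals the partner surplus, the partner charge minus the substrate charge, over the substrate charge. No rate enters it. For alpha the surplus is 50.0%, so bis adduct stands at 50.0% or above and substrate at 25.0% or below. Alpha's other mono adduct then trails its bis adduct by 3 times the substrate left. For beta the surplus is negative, and substrate leads bis adduct by 50.0%.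

One objection stands: partner was never read, so its end is assumed, and a species never read may shift the balance. Commit anyway: substrate, bis adduct, about zero.

The forecast gives substrate, other mono adduct and 0.1%, and it parts from this reckoning on alpha: “Any incomplete second addition favours the other mono adduct”.

Beta ends with substrate at 62.8% and single product at 0%; alpha ends with bis adduct at 70.7%, more than its substrate or other mono adduct.

    substrate + single product → side product (k = 0.330 /M/min)
    substrate + partner → other mono adduct (k = 6.70 /M/min)
    partner + other mono adduct → bis adduct (k = 20.0 /M/min)
    partner + single product → bis adduct (k = 0.310 /M/min)
    substrate + partner ⇌ single product (K = 56.0 /M, k = 7.10 /M/min)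

Alpha's partner stands at 0%, and its bis adduct minus substrate, less the 4.31% of side product divided by two, is 50 percentage points, against the surplus of 50.0%. For a neighbour of beta charged with 0.020 M of substrate, the surplus is 25.0%; that flask ends with bis adduct at 56.3% and substrate at 30.0%, 26 points apart.

The numbers in the tables stem from a simulated flask on assumed constants; noise was put on by code.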